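Numbering: C1' is the benzylic carbon and C17' the chain methyl; the alkene is C8'=C9' (Z) and the carbinol is C11' (S); the only ring is the resorcinol benzene ring, which is bought intact.
Retrosynthesis: the two phenols are masked as methoxymethyl ethers, then the chain is cut on both sides of the alkene, at C7'–C8' and C9'–C10', into a 7-arylheptyl iodide, acetylene (C8' and C9') and (S)-1,2-epoxyoctane (C10' to C17'); the iodide is cut further at the aryl–C1' bond.
Enabling feature: the cis C8'=C9' unit has a CH2 on each side (C7' and C10'), and C10' is the single atom between it and the C11' carbinol. This is the pattern left when an alkylcopper adds syn to acetylene and the alkenylcopper then opens a terminal epoxide at its CH2.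
Forward order: aryl–C1' by B-alkyl Suzuki coupling, bromide-to-iodide exchange, then C7'–C8' and C9'–C10' in one flask around acetylene, then removal of the acetals; no ring is formed at any stage.
Stereochemistry: C11' comes from hydrolytic kinetic resolution of racemic 1,2-epoxyoctane and is never a reacting centre afterwards; the Z geometry comes from the syn carbocupration.

Key step: step 5

Remark: the (S,S) enantiomer of the cobalt salen catalyst is taken to hydrolyse the R enantiomer of an unbranched 1,2-epoxyalkane faster, so that the S epoxide is the one recovered; its sign of rotation is to be checked before use.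

Step 1
Reactants: 1 5-bromobenzene-1,3-diol (5-bromoresorcinol)
Product: 2 1-bromo-3,5-bis(methoxymethoxy)benzene
Conditions: MOMCl (2.5 equiv), i-Pr2NEt (3 equiv), CH2Cl2, 0 °C to rt
Reagents that add atoms: chloromethyl methyl ether, COCCl
Why: Williamson-type O-alkylation of both phenols by the reactive α-chloro ether should be clean, and the resulting methoxymethyl ethers withstand the palladium coupling, the halide exchange and the organometallic step that follow.

Step 2
Reactants: 3 7-bromohept-1-ene; 2 1-bromo-3,5-bis(methoxymethoxy)benzene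
Product: 5 1-(7-bromoheptyl)-3,5-bis(methoxymethoxy)benzene, via B-(7-bromoheptyl)-9-BBN 4 (not isolated)
Conditions: 3 (1.2 equiv), 9-BBN (1.25 equiv), THF, 0 °C to rt; then 2, PdCl2(dppf) (3 mol %), 3 M aq K3PO4 (3 equiv), DMF, 50 °C
Reagents that add atoms: none
Why: Anti-Markovnikov hydroboration of the terminal alkene followed by B-alkyl Suzuki–Miyaura coupling should join the primary carbon to the aryl bromide, and the unactivated primary carbon–bromine bond is expected to survive because zerovalent palladium carrying dppf inserts into aryl bromides far faster than into alkyl bromides and phosphate at 50 °C is too weak a nucleophile to displace it.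

Step 3
Reactants: 5 1-(7-bromoheptyl)-3,5-bis(methoxymethoxy)benzene
Product: 6 1-(7-iodoheptyl)-3,5-bis(methoxymethoxy)benzene
Conditions: NaI (3 equiv), acetone, reflux
Reagents that add atoms: sodium iodide, [Na+].[I-]
Why: Finkelstein exchange (SN2 at an unhindered primary carbon, driven by precipitation of NaBr) should give the iodide, which is needed because only a primary iodide exchanges cleanly with t-BuLi.

Step 4
Reactants: 7 racemic 1,2-epoxyoctane
Product: 8 (S)-1,2-epoxyoctane
Conditions: (S,S)-(salen)Co(OAc) (0.5 mol %; salen = N,N'-bis(3,5-di-tert-butylsalicylidene)cyclohexane-1,2-diaminate), H2O (0.55 equiv), THF (minimal), 0 °C to rt; distillation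
Reagents that add atoms: none
Why: In this hydrolytic kinetic resolution of a terminal epoxide (Jacobsen type) the chiral trivalent cobalt complex delivers water to the CH2 of the R epoxide much faster than to the S epoxide, so the S epoxide should be left in high enantiomeric purity and can be distilled from the diol; this is the origin of the C11' configuration.

Step 5
Reactants: 6 1-(7-iodoheptyl)-3,5-bis(methoxymethoxy)benzene; 9 acetylene; 8 (S)-1,2-epoxyoctane
Product: 13 (7S,9Z)-17-[3,5-bis(methoxymethoxy)phenyl]heptadec-9-en-7-ol, via 7-arylheptyllithium 10 (not isolated), via lithium dialkylcuprate 11 (not isolated), via lithium Z-dialkenylcuprate 12 (not isolated)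
Conditions: 6 (2.0 equiv), t-BuLi (4.0 equiv, titrated), Et2O/pentane, −78 °C; CuBr·SMe2 (1.0 equiv), −78 to −40 °C; HC≡CH (2.0 equiv, acetone-free, measured by gas burette), −50 to −25 °C; 8 (1.0 equiv), THF, −40 to −10 °C; aq NH4Cl
Reagents that add atoms: none
Why: Iodine–lithium exchange with two equivalents of t-BuLi should give the primary alkyllithium 10 at −78 °C faster than any proton abstraction from the ring position between the two acetal oxygens, and CuBr·SMe2 combines two of these into the Gilman-type cuprate 11. Each alkyl–copper bond of 11 then adds across one acetylene by a concerted syn carbometalation (Normant carbocupration), so that the new C7'–C8' bond and copper end up cis and 12 is Z by mechanism; alkenylcopper species hold their geometry at these temperatures. One alkenyl ligand of 12 attacks the CH2 of epoxide 8 in an SN2 opening with retention at the sp2 carbon, forming C9'–C10'; the closest known reaction type is the opening of terminal epoxides by Z-dialkenylcuprates to give Z-homoallylic alcohols. No ring is closed and no stereocentre is created: C11' is not a reacting centre and keeps the S configuration of 8, while the Z geometry is fixed by the syn addition. The step needs single addition to acetylene, secured by a measured two equivalents of gas and a temperature kept below −25 °C where the alkenylcuprate does not add to a second acetylene, and attack at the terminal epoxide carbon, secured by the steric bias of the monosubstituted epoxide. Only one alkenyl ligand is counted on for transfer, the other being protonated to a terminal alkene at work-up, which is why 6 is used in twofold amount.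

Step 6
Reactants: 13 (7S,9Z)-17-[3,5-bis(methoxymethoxy)phenyl]heptadec-9-en-7-ol
Product: 14 5-[(8Z,11S)-11-hydroxyheptadec-8-en-1-yl]benzene-1,3-diol (CNP0134805.1)
Conditions: HCl (1 M in MeOH), 40 °C
Reagents that add atoms: none
Why: Acid-catalysed acetal exchange with methanol (transacetalisation) should free both phenols, while the isolated Z alkene and the secondary homoallylic alcohol offer no easily ionised position in dilute acid, so geometry and configuration are expected to be kept.

Compound list
1 | 5-bromobenzene-1,3-diol (5-bromoresorcinol) | Oc1cc(O)cc(Br)c1 | starting material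
2 | 1-bromo-3,5-bis(methoxymethoxy)benzene | COCOc1cc(Br)cc(OCOC)c1 | intermediate
3 | 7-bromohept-1-ene | C=CCCCCCBr | starting material
4 | 9-(7-bromoheptyl)-9-borabicyclo[3.3.1]nonane [B-(7-bromoheptyl)-9-BBN] | BrCCCCCCCB1C2CCCC1CCC2 | intermediate
5 | 1-(7-bromoheptyl)-3,5-bis(methoxymethoxy)benzene | COCOc1cc(CCCCCCCBr)cc(OCOC)c1 | intermediate
6 | 1-(7-iodoheptyl)-3,5-bis(methoxymethoxy)benzene | COCOc1cc(CCCCCCCI)cc(OCOC)c1 | intermediate
7 | racemic 1,2-epoxyoctane (2-hexyloxirane) | CCCCCCC1CO1 | starting material
8 | (S)-1,2-epoxyoctane [(2S)-2-hexyloxirane] | CCCCCC[C@H]1CO1 | intermediate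
9 | acetylene | C#C | starting material
10 | {7-[3,5-bis(methoxymethoxy)phenyl]heptyl}lithium | [Li]CCCCCCCc1cc(OCOC)cc(OCOC)c1 | intermediate
11 | lithium bis{7-[3,5-bis(methoxymethoxy)phenyl]heptyl}cuprate | [Li+].COCOc1cc(CCCCCCC[Cu-]CCCCCCCc2cc(OCOC)cc(OCOC)c2)cc(OCOC)c1 | intermediate
12 | lithium bis{(1Z)-9-[3,5-bis(methoxymethoxy)phenyl]non-1-en-1-yl}cuprate | [Li+].COCOc1cc(CCCCCCC/C=C\[Cu-]/C=C\CCCCCCCc2cc(OCOC)cc(OCOC)c2)cc(OCOC)c1 | intermediate
13 | (7S,9Z)-17-[3,5-bis(methoxymethoxy)phenyl]heptadec-9-en-7-ol | CCCCCC[C@H](O)C/C=C\CCCCCCCc1cc(OCOC)cc(OCOC)c1 | intermediate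
14 | 5-[(8Z,11S)-11-hydroxyheptadec-8-en-1-yl]benzene-1,3-diol | CCCCCC[C@H](O)C/C=C\CCCCCCCc1cc(O)cc(O)c1 | target

Total step count: 6.
Longest linear sequence: 5 steps (steps 1, 2, 3, 5, 6) from 5-bromoresorcinol; step 4 is a one-step side branch.

Steps most likely to fail

Step 5. What may go wrong: proton abstraction from the ring position between the two acetal oxygens by the alkyllithium before it reaches copper, addition of the alkenylcuprate to a second acetylene, or thermal decay of the alkenylcuprate before it has opened the epoxide. The fallback sets out from 6 (and uses 8) and comes back at 13; it makes the same two bonds one at a time through an alkyne. Displacement of iodide in 6 by LiC≡CH·H2NCH2CH2NH2 in DMSO at rt should give 1,3-bis(methoxymethoxy)-5-(non-8-yn-1-yl)benzene F1. Treatment with n-BuLi in THF at −78 °C converts it into {9-[3,5-bis(methoxymethoxy)phenyl]non-1-yn-1-yl}lithium F2, which in the presence of BF3·OEt2 opens 8 at its CH2 to give (7S)-17-[3,5-bis(methoxymethoxy)phenyl]heptadec-9-yn-7-ol F3. Semihydrogenation of F3 over Pd/CaCO3 poisoned with Pb(OAc)2 (quinoline, H2 1 atm, EtOAc) returns to 13, the Z geometry then resting on cis delivery of hydrogen.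

Step 2. What may go wrong: loss of the primary bromide under the coupling conditions (substitution by the aqueous base, or palladium insertion followed by β-hydride elimination) and protodeboronation of the alkylborane. The fallback sets out from 2 and comes back at 6, bypassing 5 and step 3. Sonogashira coupling of 2 with commercial hept-6-yn-1-ol (PdCl2(PPh3)2, CuI, Et3N, 70 °C) should give 7-[3,5-bis(methoxymethoxy)phenyl]hept-6-yn-1-ol F4. Hydrogenation over Pd/C (H2, EtOAc) gives 7-[3,5-bis(methoxymethoxy)phenyl]heptan-1-ol F5, and Appel-type iodination (I2, PPh3, imidazole, CH2Cl2, 0 °C) gives 6.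

Step 6. What may go wrong: alkylation of the liberated, very electron-rich resorcinol ring by the formaldehyde equivalents released in acid (hydroxymethylation or methylene bridging), or incomplete cleavage of the second acetal. The fallback sets out from 1 and comes back at 14; the phenols are carried as triisopropylsilyl ethers, which fluoride removes without acid and without an electrophilic by-product. Treatment of 1 with i-Pr3SiCl and imidazole in DMF should give 1-bromo-3,5-bis[(triisopropylsilyl)oxy]benzene F6, and coupling with 4 as in step 2 gives 1-(7-bromoheptyl)-3,5-bis[(triisopropylsilyl)oxy]benzene F7. NaI in acetone then gives 1-(7-iodoheptyl)-3,5-bis[(triisopropylsilyl)oxy]benzene F8. The sequence of step 5 then runs through {7-[3,5-bis(triisopropylsilyloxy)phenyl]heptyl}lithium F9, lithium bis{7-[3,5-bis(triisopropylsilyloxy)phenyl]heptyl}cuprate F10 and lithium bis{(1Z)-9-[3,5-bis(triisopropylsilyloxy)phenyl]non-1-en-1-yl}cuprate F11 to (7S,9Z)-17-{3,5-bis[(triisopropylsilyl)oxy]phenyl}heptadec-9-en-7-ol F12. Bu4NF in THF at 0 °C then gives 14.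

Further compounds
F1 | step 5 | 1,3-bis(methoxymethoxy)-5-(non-8-yn-1-yl)benzene | C#CCCCCCCCc1cc(OCOC)cc(OCOC)c1
F2 | step 5 | {9-[3,5-bis(methoxymethoxy)phenyl]non-1-yn-1-yl}lithium | [Li]C#CCCCCCCCc1cc(OCOC)cc(OCOC)c1
F3 | step 5 | (7S)-17-[3,5-bis(methoxymethoxy)phenyl]heptadec-9-yn-7-ol | CCCCCC[C@H](O)CC#CCCCCCCCc1cc(OCOC)cc(OCOC)c1
F4 | step 2 | 7-[3,5-bis(methoxymethoxy)phenyl]hept-6-yn-1-ol | OCCCCCC#Cc1cc(OCOC)cc(OCOC)c1
F5 | step 2 | 7-[3,5-bis(methoxymethoxy)phenyl]heptan-1-ol | OCCCCCCCc1cc(OCOC)cc(OCOC)c1
F6 | step 6 | 1-bromo-3,5-bis[(triisopropylsilyl)oxy]benzene | Brc1cc(O[Si](C(C)C)(C(C)C)C(C)C)cc(O[Si](C(C)C)(C(C)C)C(C)C)c1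
F7 | step 6 | 1-(7-bromoheptyl)-3,5-bis[(triisopropylsilyl)oxy]benzene | BrCCCCCCCc1cc(O[Si](C(C)C)(C(C)C)C(C)C)cc(O[Si](C(C)C)(C(C)C)C(C)C)c1
F8 | step 6 | 1-(7-iodoheptyl)-3,5-bis[(triisopropylsilyl)oxy]benzene | ICCCCCCCc1cc(O[Si](C(C)C)(C(C)C)C(C)C)cc(O[Si](C(C)C)(C(C)C)C(C)C)c1
F9 | step 6 | {7-[3,5-bis(triisopropylsilyloxy)phenyl]heptyl}lithium | [Li]CCCCCCCc1cc(O[Si](C(C)C)(C(C)C)C(C)C)cc(O[Si](C(C)C)(C(C)C)C(C)C)c1
F10 | step 6 | lithium bis{7-[3,5-bis(triisopropylsilyloxy)phenyl]heptyl}cuprate | [Li+].CC(C)[Si](Oc1cc(CCCCCCC[Cu-]CCCCCCCc2cc(O[Si](C(C)C)(C(C)C)C(C)C)cc(O[Si](C(C)C)(C(C)C)C(C)C)c2)cc(O[Si](C(C)C)(C(C)C)C(C)C)c1)(C(C)C)C(C)C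
F11 | step 6 | lithium bis{(1Z)-9-[3,5-bis(triisopropylsilyloxy)phenyl]non-1-en-1-yl}cuprate | [Li+].CC(C)[Si](Oc1cc(CCCCCCC/C=C\[Cu-]/C=C\CCCCCCCc2cc(O[Si](C(C)C)(C(C)C)C(C)C)cc(O[Si](C(C)C)(C(C)C)C(C)C)c2)cc(O[Si](C(C)C)(C(C)C)C(C)C)c1)(C(C)C)C(C)C
F12 | step 6 | (7S,9Z)-17-{3,5-bis[(triisopropylsilyl)oxy]phenyl}heptadec-9-en-7-ol | CCCCCC[C@H](O)C/C=C\CCCCCCCc1cc(O[Si](C(C)C)(C(C)C)C(C)C)cc(O[Si](C(C)C)(C(C)C)C(C)C)c1
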